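**Assumption:** methyl (R)-3-hydroxytetradecanoate (bulk orlistat intermediate, ≥98 % ee) is bought as such; the target's single stereocentre is (R) and is carried over from it unchanged.

## Retrosynthetic overview

1. Quinone 10 ⇐ Teuber oxidation of phenol 9 (new C=O para to OH, between OMe and the side chain); 9 ⇐ O-acetylation of carbinol 7.
2. The benzene ring of 7 (the only ring formed) ⇐ C2→C7 aldol condensation/aromatisation of a linear enol-ether tetraketide 4 with loss of the C1 carboxyl as CO2. This is the alkylresorcinol folding, with (R)-3-hydroxytetradecanoyl as starter unit.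
3. The tetraketide is never handled open-chain: it is released in the flask from keto-pyrone 3, a masked triacetate that already carries the O-methyl group.
4. 3 ⇐ C-acylation of laterally lithiated 4-methoxy-6-methyl-2-pyrone 2 with unprotected hydroxy ester 1.
5. Ring order: pyrone (bought, sacrificial, opened) → benzene ring (step 2) → quinone by oxidation of that same ring (step 4).

## Route

Step 1
Reactants: 1 methyl (R)-3-hydroxytetradecanoate; 2 4-methoxy-6-methyl-2H-pyran-2-one
Product: 3 6-[(4R)-4-hydroxy-2-oxopentadecyl]-4-methoxy-2H-pyran-2-one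
Conditions: 2 (2.3 equiv), LDA (2.3 equiv), THF, −78 °C, 30 min; then Li alkoxide of 1 (1 + 1.0 equiv LDA, THF, −78 °C), −78 → −30 °C, 3 h; AcOH quench at −78 °C
Reagents that add atoms: none
Why: Lateral (vinylogous) lithiation of the pyrone methyl group followed by crossed Claisen condensation with the methyl ester, whose hydroxyl is masked in situ as the lithium alkoxide (the same tactic as Claisen condensations of lithium enolates with unprotected β-hydroxy esters, the second equivalent of anion deprotonating the more acidic product); the (R)-carbinol comes with 1 and is not touched because its O–C bond and its α-carbon are not involved.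

Step 2
Reactants: 3 6-[(4R)-4-hydroxy-2-oxopentadecyl]-4-methoxy-2H-pyran-2-one
Product: 7 3-[(2R)-2-hydroxytridecyl]-5-methoxyphenol, via ring-opened keto ester 4 (not isolated), via methyl benzoate 5 (not isolated), via benzoic acid 6 (not isolated)
Conditions: KOH (8 equiv), MeOH, N2, 0 → 65 °C, 4 h; then H2O/ethylene glycol (1:1), MeOH distilled out, 120 °C, 8 h; 1 M HCl to pH 5
Reagents that add atoms: none
Why: Methoxide opens the pyrone to the dienolate of 4, whose ester α-carbon (C2) adds 6-exo to the C7 ketone and dehydration/enolisation gives benzoate 5 (the biogenetic-type pyrone-to-resorcylate aldol ring transformation), after which hot aqueous alkali saponifies the ester and the 2,6-disubstituted 4-oxidobenzoate 6 loses CO2 by ipso-protonation (decarboxylative saponification of a resorcylate); no stereocentre is formed, and the existing carbinol is protected from E1cB loss and retro-aldol because its β-ketone is held as the 1,3-diketonate until the ring aromatises.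

Step 3
Reactants: 7 3-[(2R)-2-hydroxytridecyl]-5-methoxyphenol
Product: 9 (2R)-1-(3-hydroxy-5-methoxyphenyl)tridecan-2-yl acetate, via diacetate 8 (not isolated)
Conditions: Ac2O (2.5 equiv), pyridine, DMAP (5 mol %), CH2Cl2, 23 °C, 2 h; then pyrrolidine (3 equiv), 0 → 23 °C, 30 min
Reagents that add atoms: acetic anhydride CC(=O)OC(C)=O
Why: Exhaustive DMAP-catalysed O-acetylation followed by chemoselective aminolysis of the aryl acetate (phenoxide is by far the better leaving group, so the secondary alkyl acetate is inert to pyrrolidine at room temperature); acylation occurs at oxygen, so the (R)-centre is retained.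

Step 4
Reactants: 9 (2R)-1-(3-hydroxy-5-methoxyphenyl)tridecan-2-yl acetate
Product: 10 (2R)-1-(5-methoxy-3,6-dioxocyclohexa-1,4-dien-1-yl)tridecan-2-yl acetate
Conditions: (KSO3)2NO (2.5 equiv), aq. KH2PO4 (pH ≈ 6), acetone, 0 → 23 °C, 2 h
Reagents that add atoms: Fremy's salt (dipotassium nitrosodisulfonate) [K+].[K+].[O-]S(=O)(=O)N([O])S(=O)(=O)[O-]
Why: Teuber oxidation, in which Fremy's radical abstracts the phenolic hydrogen and a second equivalent couples at the free para carbon (the same regiochemistry as the known oxidation of 3-methoxy-5-pentylphenol to primin) before loss of imidodisulfonate gives the 2-methoxy-6-alkyl-1,4-benzoquinone; the near-neutral buffer leaves the secondary acetate and its stereocentre untouched.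

## Compound list

1 | methyl (R)-3-hydroxytetradecanoate | CCCCCCCCCCC[C@H](CC(=O)OC)O | starting material
2 | 4-methoxy-6-methyl-2H-pyran-2-one | CC1=CC(OC)=CC(=O)O1 | starting material
3 | 6-[(4R)-4-hydroxy-2-oxopentadecyl]-4-methoxy-2H-pyran-2-one | CCCCCCCCCCC[C@H](CC(=O)CC1=CC(OC)=CC(=O)O1)O | intermediate
4 | methyl (2E,9R)-9-hydroxy-3-methoxy-5,7-dioxoicos-2-enoate (present as its enolate) | CCCCCCCCCCC[C@H](CC(=O)CC(=O)C/C(OC)=C\C(=O)OC)O | intermediate
5 | methyl 4-hydroxy-6-[(2R)-2-hydroxytridecyl]-2-methoxybenzoate | CCCCCCCCCCC[C@H](Cc1cc(O)cc(OC)c1C(=O)OC)O | intermediate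
6 | 4-hydroxy-6-[(2R)-2-hydroxytridecyl]-2-methoxybenzoic acid (present as its potassium salt) | CCCCCCCCCCC[C@H](Cc1cc(O)cc(OC)c1C(=O)O)O | intermediate
7 | 3-[(2R)-2-hydroxytridecyl]-5-methoxyphenol | CCCCCCCCCCC[C@H](Cc1cc(O)cc(OC)c1)O | intermediate
8 | 3-[(2R)-2-acetoxytridecyl]-5-methoxyphenyl acetate | CCCCCCCCCCC[C@H](Cc1cc(OC(C)=O)cc(OC)c1)OC(C)=O | intermediate
9 | (2R)-1-(3-hydroxy-5-methoxyphenyl)tridecan-2-yl acetate | CCCCCCCCCCC[C@H](Cc1cc(O)cc(OC)c1)OC(C)=O | intermediate
10 | (2R)-1-(5-methoxy-3,6-dioxocyclohexa-1,4-dien-1-yl)tridecan-2-yl acetate | CCCCCCCCCCC[C@H](CC1=CC(=O)C=C(OC)C1=O)OC(C)=O | target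

## Step count and risks

Total steps: 4. Longest linear sequence: 4 (1 or 2 → 3 → 7 → 9 → 10).

**Step 1 (most likely to fail).** The pyrone anion is a stabilised, fairly soft nucleophile and the β-oxido methyl ester a modest electrophile, so acylation may be slower than self-condensation of the anion on warming. Fallback: set out from 1 again but change the nucleophile to the dianion of triacetic acid lactone (4-hydroxy-6-methyl-2H-pyran-2-one, bought; 2 equiv LDA per pyrone, THF, −78 → 0 °C). Its terminal carbanion acylates readily with methyl esters and gives 4-hydroxy-6-[(4R)-4-hydroxy-2-oxopentadecyl]-2H-pyran-2-one F1. The acidic 4-OH alone is then methylated (Me2SO4 1.05 equiv, K2CO3, acetone, 23 °C), and the route is rejoined at 3.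

**Step 2 (second most likely to fail).** Two things can go wrong: the cascade may close Claisen-wise or cleave by retro-Claisen instead of by aldol, and the para-hydroxy/ortho-methoxy acid 6 may decarboxylate too slowly in alkali, in which case it is lost as its δ-lactone on acidification. Fallback: set out from 1 and build the free tetraketide ester instead of the pyrone. The trianion of bought methyl 3,5-dioxohexanoate (3 equiv LDA, THF, −78 → 0 °C) is acylated at its terminal carbon by 1 to give methyl (9R)-9-hydroxy-3,5,7-trioxoicosanoate F2. At pH 9–10 this closes by the same C2→C7 aldol to methyl 2,4-dihydroxy-6-[(2R)-2-hydroxytridecyl]benzoate F3, which lactonises on acidification to (3R)-6,8-dihydroxy-3-undecyl-3,4-dihydro-1H-isochromen-1-one F4. The non-chelated 6-OH is methylated (MeI 1.1 equiv, K2CO3, acetone) to (3R)-8-hydroxy-6-methoxy-3-undecyl-3,4-dihydro-1H-isochromen-1-one F5. Hot NaOH (H2O/ethylene glycol, 120 °C) opens the lactone to 2-hydroxy-6-[(2R)-2-hydroxytridecyl]-4-methoxybenzoic acid F6, a salicylate-type resorcylic acid that decarboxylates under these conditions, and the route is rejoined at 7.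

**Step 4 (third).** The para position is flanked by OMe and the side chain, so ortho-quinone formation or oxidative coupling could compete, and the lipophilic substrate may react sluggishly in the aqueous medium. Fallback: set out from 7, oxidise before acylating and change the oxidation mode. O2 (1 atm) with Co(salen) (10 mol %) in DMF at 23 °C gives 2-[(2R)-2-hydroxytridecyl]-6-methoxycyclohexa-2,5-diene-1,4-dione F7. The side-chain alcohol is then acetylated on the quinone under non-nucleophilic conditions (AcCl, 2,6-lutidine, CH2Cl2, 0 °C), which arrives directly at 10.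

## Further compounds

F1 | step 1 | 4-hydroxy-6-[(4R)-4-hydroxy-2-oxopentadecyl]-2H-pyran-2-one | CCCCCCCCCCC[C@H](CC(=O)CC1=CC(O)=CC(=O)O1)O
F2 | step 2 | methyl (9R)-9-hydroxy-3,5,7-trioxoicosanoate | CCCCCCCCCCC[C@H](CC(=O)CC(=O)CC(=O)CC(=O)OC)O
F3 | step 2 | methyl 2,4-dihydroxy-6-[(2R)-2-hydroxytridecyl]benzoate | CCCCCCCCCCC[C@H](Cc1cc(O)cc(O)c1C(=O)OC)O
F4 | step 2 | (3R)-6,8-dihydroxy-3-undecyl-3,4-dihydro-1H-isochromen-1-one | CCCCCCCCCCC[C@@H]1Cc2cc(O)cc(O)c2C(=O)O1
F5 | step 2 | (3R)-8-hydroxy-6-methoxy-3-undecyl-3,4-dihydro-1H-isochromen-1-one | CCCCCCCCCCC[C@@H]1Cc2cc(OC)cc(O)c2C(=O)O1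
F6 | step 2 | 2-hydroxy-6-[(2R)-2-hydroxytridecyl]-4-methoxybenzoic acid | CCCCCCCCCCC[C@H](Cc1cc(OC)cc(O)c1C(=O)O)O
F7 | step 4 | 2-[(2R)-2-hydroxytridecyl]-6-methoxycyclohexa-2,5-diene-1,4-dione | CCCCCCCCCCC[C@H](CC1=CC(=O)C=C(OC)C1=O)O
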